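The 1,2-dioxane ring is opened retrosynthetically at C4–C5, because C4 and C5 are its only two plain methylene carbons and can therefore be linked last as an alkene. Ring-closing metathesis of an acyclic bis-allylic mixed peroxyketal forms C4=C5 and the six-membered ring in a single operation, with O1–O2, the C6 ketal and the C3 stereocentre already in place. The precursor is a peroxide carrying on one oxygen an enantiopure secondary allylic carbon (C3, with a PMB-protected hydroxyethyl arm) and on the other a methoxy-substituted vinyl ketal carbon (C6, with a silyl-protected hydroxybutyl arm). Alkene reduction, acid equilibration at C6, Sonogashira side-chain assembly and oxidation of the C3 arm finish the route.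

Key step: step 10

Remark on numbering: in all names the ring atoms are O1, O2, C3 (CH bearing the acetic acid arm), C4, C5, C6 (ketal carbon).
Remark on descriptors: C3 is labelled R in 8, 15 and 16 and S from 17 onward only because the CIP ranking of its carbon substituents changes when C4=C5 is saturated; the spatial arrangement is the same throughout.

Step 1
Reactants: 1 propane-1,3-diol (3 equiv)
Product: 2 3-[(4-methoxybenzyl)oxy]propan-1-ol
Conditions: NaH (1.0 equiv), PMBCl (1.0 equiv), Bu4NI (cat.), THF/DMF, 0 °C to rt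
Reagents that add atoms: 4-methoxybenzyl chloride, COc1ccc(CCl)cc1
Why: Williamson ether synthesis, in which the excess of the symmetrical diol should hold the reaction at mono-alkylation.

Step 2
Reactants: 2 3-[(4-methoxybenzyl)oxy]propan-1-ol
Product: 3 3-[(4-methoxybenzyl)oxy]propanal
Conditions: TEMPO (10 mol %), PhI(OAc)2 (1.1 equiv), CH2Cl2, rt
Reagents that add atoms: none
Why: TEMPO-catalysed oxoammonium oxidation stops at the aldehyde under anhydrous, non-basic conditions, so the β-alkoxy aldehyde should not eliminate and the PMB ether is untouched.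

Step 3
Reactants: 3 3-[(4-methoxybenzyl)oxy]propanal; 4 vinylmagnesium bromide
Product: 5 racemic 5-[(4-methoxybenzyl)oxy]pent-1-en-3-ol
Conditions: THF, −78 to 0 °C; then sat. aq. NH4Cl
Reagents that add atoms: vinylmagnesium bromide (compound 4), C=C[Mg]Br
Why: Grignard 1,2-addition to an aldehyde gives the secondary allylic alcohol as the racemate.

Step 4
Reactants: 5 racemic 5-[(4-methoxybenzyl)oxy]pent-1-en-3-ol
Product: 6 (3S)-5-[(4-methoxybenzyl)oxy]pent-1-en-3-ol
Conditions: Ti(OiPr)4 (1.0 equiv), D-(−)-diisopropyl tartrate (1.2 equiv), t-BuOOH (0.6 equiv), 4 Å sieves, CH2Cl2, −20 °C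
Reagents that add atoms: none
Why: Sharpless kinetic resolution, in which the titanium tartrate complex of the D-tartrate epoxidises the 3R alcohol much faster, so the 3S alcohol should be recovered enantioenriched and is separable from the polar epoxy alcohol.

Step 5
Reactants: 6 (3S)-5-[(4-methoxybenzyl)oxy]pent-1-en-3-ol
Product: 8 (3R)-3-hydroperoxy-5-[(4-methoxybenzyl)oxy]pent-1-ene, via allylic mesylate 7 (not isolated)
Conditions: Ms2O, Et3N, THF, −30 °C; then added cold to urea·H2O2 (10 equiv), CsOH·H2O (4 equiv), DMF, 0 °C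
Reagents that add atoms: hydrogen peroxide (as its urea adduct), OO; methanesulfonic anhydride, CS(=O)(=O)OS(C)(=O)=O (mesyl group of 7 only)
Why: Sulfonylation followed by SN2 displacement of the sulfonate by hydroperoxide anion should invert the carbinol carbon (3S to 3R), and chloride-free mesylation, a dipolar aprotic medium, low temperature and a large excess of the small HOO– nucleophile are chosen to favour direct attack over ionisation, SN2′ attack and double alkylation.

Step 6
Reactants: 9 tetrahydrofuran
Product: 10 tert-butyl(4-iodobutoxy)diphenylsilane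
Conditions: TBDPSCl, NaI, MeCN, rt to 55 °C
Reagents that add atoms: tert-butyl(chloro)diphenylsilane, CC(C)(C)[Si](Cl)(c1ccccc1)c1ccccc1; sodium iodide, [Na+].[I-]
Why: Silyl iodide ether cleavage, in which the silyl iodide formed in situ silylates the ring oxygen and iodide opens the oxonium ion at the α-carbon.

Step 7
Reactants: 11 methoxyallene (1-methoxypropa-1,2-diene); 10 tert-butyl(4-iodobutoxy)diphenylsilane
Product: 13 tert-butyl[(5-methoxyhepta-5,6-dien-1-yl)oxy]diphenylsilane, via 1-lithio-1-methoxyallene 12 (not isolated)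
Conditions: n-BuLi, THF, −78 to −40 °C; then 10, −78 °C to rt
Reagents that add atoms: n-butyllithium, [Li]CCCC (lithium of 12 only)
Why: α-Lithiation of an alkoxyallene and SN2 alkylation with a primary iodide put the chain on the oxygen-bearing allene carbon, making the lithioallene an acryloyl anion equivalent.

Step 8
Reactants: 13 tert-butyl[(5-methoxyhepta-5,6-dien-1-yl)oxy]diphenylsilane
Product: 14 tert-butyl[(5,5-dimethoxyhept-6-en-1-yl)oxy]diphenylsilane
Conditions: MeOH, PPTS (2 mol %), 0 °C; Et3N quench
Reagents that add atoms: methanol, CO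
Why: Acid-catalysed addition of an alcohol to an alkoxyallene, in which protonation at the central allene carbon gives a methoxy-stabilised allyl-type oxocarbenium ion that methanol captures at the oxygen-bearing carbon under kinetic control, so the vinyl ketone dimethyl ketal forms without a free enone ever meeting methanol.

Step 9
Reactants: 8 (3R)-3-hydroperoxy-5-[(4-methoxybenzyl)oxy]pent-1-ene; 14 tert-butyl[(5,5-dimethoxyhept-6-en-1-yl)oxy]diphenylsilane (1.5 equiv)
Product: 15 (3R)-5-[(4-methoxybenzyl)oxy]pent-1-en-3-yl 7-[(tert-butyldiphenylsilyl)oxy]-3-methoxyhept-1-en-3-yl peroxide (both epimers at the ketal carbon)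
Conditions: PPTS (10 mol %), 4 Å sieves, CH2Cl2, 0 °C to rt; Et3N quench
Reagents that add atoms: none
Why: Acid-catalysed transketalisation, in which the ketal ionises to the same oxocarbenium ion as in step 8 and the hydroperoxide captures it at the ketal carbon while the sieves take up methanol; the new ketal centre forms as both epimers, which is harmless because C6 is equilibrated in step 12.

Step 10
Reactants: 15 mixed peroxyketal (both epimers at the ketal carbon)
Product: 16 (3R)-6-{4-[(tert-butyldiphenylsilyl)oxy]butyl}-6-methoxy-3-{2-[(4-methoxybenzyl)oxy]ethyl}-3,6-dihydro-1,2-dioxine (both C6 epimers)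
Conditions: Hoveyda–Grubbs second-generation catalyst (H2IMes)Cl2Ru=CH(C6H4-2-OiPr) (5–10 mol %), 1,4-benzoquinone (10 mol %), CH2Cl2 (0.005 M), 40 °C, argon sparge; ethyl vinyl ether quench, silica filtration
Reagents that add atoms: none
Why: Ring-closing olefin metathesis: the ruthenium alkylidene first exchanges onto the less hindered vinyl group at the secondary C3 carbon, adds intramolecularly to the vinyl group on the ketal carbon to give a ruthenacyclobutane, and cycloreverts with loss of ethene to leave the C4=C5 double bond. The closest known chemistry is the ring-closing metathesis of acrolein-derived mixed allylic acetals to 2-alkoxy-3,6-dihydro-2H-pyrans, together with the tolerance of ruthenium carbenes for allylic dialkyl peroxides in cross-metathesis. The single ring is closed by C=C formation between the two allylic carbons of the peroxide tether, a six-membered closure that can only give the cis ring alkene and is helped by the gauche C–O–O–C arrangement and the fully substituted ketal carbon. No stereocentre is formed: C3 is carried unchanged from hydroperoxide 8 and the C6 mixture is left for step 12. The step needs chemoselectivity (metathesis instead of O–O cleavage or double-bond migration) and cyclisation instead of oligomerisation, which the phosphine-free catalyst, benzoquinone, high dilution, the absence of free OH or base, and prompt removal of ruthenium before concentration are meant to secure.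

Step 11
Reactants: 16 dihydrodioxine (both C6 epimers)
Product: 17 (3S)-6-{4-[(tert-butyldiphenylsilyl)oxy]butyl}-6-methoxy-3-{2-[(4-methoxybenzyl)oxy]ethyl}-1,2-dioxane (both C6 epimers)
Conditions: KO2CN=NCO2K (excess, portionwise), AcOH, CH2Cl2, 0 °C to rt
Reagents that add atoms: none
Why: Diimide reduction (concerted syn transfer of two hydrogens) saturates the cis ring alkene without touching the O–O bond, and the mildly acidic, amine-free medium avoids Kornblum–DeLaMare opening of the allylic peroxide; C3 is not involved.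

Step 12
Reactants: 17 saturated peroxyketal (both C6 epimers)
Product: 18 (3S,6R)-6-{4-[(tert-butyldiphenylsilyl)oxy]butyl}-6-methoxy-3-{2-[(4-methoxybenzyl)oxy]ethyl}-1,2-dioxane
Conditions: CSA (10 mol %), MeOH (5 equiv), CH2Cl2, rt; NaHCO3 quench
Reagents that add atoms: none
Why: Acid-catalysed ketal epimerisation through the ring peroxycarbenium ion (methanol leaves and re-adds) under thermodynamic control should converge on the chair with axial methoxy (anomeric stabilisation) and both carbon substituents equatorial, which is the 3S,6R isomer; the silyl ether is kept on so that no free δ-hydroxyl can spiroketalise.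

Step 13
Reactants: 18 (3S,6R) silyl ether
Product: 19 (3S,6R)-6-(4-hydroxybutyl)-6-methoxy-3-{2-[(4-methoxybenzyl)oxy]ethyl}-1,2-dioxane
Conditions: Bu4NF, AcOH (1:1), THF, 0 °C to rt; used without acidic contact
Reagents that add atoms: none
Why: Fluoride-mediated desilylation in an acetic acid-buffered, near-neutral medium, so that the C3–H next to the peroxide is not deprotonated and the freed δ-hydroxyl is not driven onto the ketal.

Step 14
Reactants: 19 primary alcohol
Product: 20 (3S,6R)-6-methoxy-3-{2-[(4-methoxybenzyl)oxy]ethyl}-6-(4-oxobutyl)-1,2-dioxane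
Conditions: Dess–Martin periodinane, pyridine, CH2Cl2, 0 °C to rt
Reagents that add atoms: none
Why: Dess–Martin oxidation of a primary alcohol to the aldehyde under pyridine-buffered, non-aqueous conditions that a peroxyketal should tolerate.

Step 15
Reactants: 20 aldehyde
Product: 21 (3S,6R)-6-methoxy-3-{2-[(4-methoxybenzyl)oxy]ethyl}-6-(pent-4-yn-1-yl)-1,2-dioxane
Conditions: dimethyl (1-diazo-2-oxopropyl)phosphonate, K2CO3, MeOH, 0 °C to rt
Reagents that add atoms: dimethyl (1-diazo-2-oxopropyl)phosphonate, CC(=O)C(=[N+]=[N-])P(=O)(OC)OC (adds the terminal alkyne carbon)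
Why: Seyferth–Gilbert homologation in its Ohira–Bestmann form converts the aldehyde into the terminal alkyne under carbonate/methanol conditions, which should be mild enough for a dialkyl peroxide without an activated α-hydrogen.

Step 16
Reactants: 22 dec-9-en-1-ol
Product: 23 dec-9-enal
Conditions: TEMPO (10 mol %), PhI(OAc)2 (1.1 equiv), CH2Cl2, rt
Reagents that add atoms: none
Why: TEMPO-catalysed oxoammonium oxidation of a primary alcohol to the aldehyde leaves the terminal alkene alone.

Step 17
Reactants: 23 dec-9-enal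
Product: 24 undec-1-en-10-yne
Conditions: dimethyl (1-diazo-2-oxopropyl)phosphonate, K2CO3, MeOH, 0 °C to rt
Reagents that add atoms: dimethyl (1-diazo-2-oxopropyl)phosphonate, CC(=O)C(=[N+]=[N-])P(=O)(OC)OC (adds the terminal alkyne carbon)
Why: Ohira–Bestmann homologation of an aliphatic aldehyde to the one-carbon-longer terminal alkyne.

Step 18
Reactants: 24 undec-1-en-10-yne
Product: 26 (1E)-1-iodoundeca-1,10-diene, via alkenylzirconocene chloride 25 (not isolated)
Conditions: Cp2Zr(H)Cl (1.05 equiv), CH2Cl2, 0 °C to rt; then I2, 0 °C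
Reagents that add atoms: iodine, II; Schwartz reagent Cp2Zr(H)Cl, [H][Zr](Cl)(C1C=CC=C1)C1C=CC=C1 (zirconocene of 25 only)
Why: Hydrozirconation–iodination, in which the zirconium hydride adds syn and at the terminus of the alkyne (faster than to the terminal alkene) and iodinolysis of the C–Zr bond proceeds with retention, fixing the E geometry.

Step 19
Reactants: 21 dioxane alkyne; 26 (1E)-1-iodoundeca-1,10-diene
Product: 27 (3S,6R)-6-[(6E)-hexadeca-6,15-dien-4-yn-1-yl]-6-methoxy-3-{2-[(4-methoxybenzyl)oxy]ethyl}-1,2-dioxane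
Conditions: Pd(PPh3)4 (5 mol %), CuI (10 mol %), i-Pr2NH, THF, rt, degassed
Reagents that add atoms: none
Why: Sonogashira coupling of a terminal alkyne with an alkenyl iodide proceeds at room temperature with retention of the E geometry, and such couplings are compatible with alkynes that carry a 1,2-dioxane.

Step 20
Reactants: 27 PMB ether
Product: 28 2-[(3S,6R)-6-[(6E)-hexadeca-6,15-dien-4-yn-1-yl]-6-methoxy-1,2-dioxan-3-yl]ethan-1-ol
Conditions: DDQ, CH2Cl2/pH 7 phosphate buffer, 0 °C
Reagents that add atoms: none
Why: Oxidative cleavage of a 4-methoxybenzyl ether by DDQ (benzylic hydride abstraction, then hydrolysis of the oxocarbenium ion) in a buffered two-phase medium should spare the peroxyketal, the enyne and the terminal alkene.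

Step 21
Reactants: 28 primary alcohol
Product: 30 2-[(3S,6R)-6-[(6E)-hexadeca-6,15-dien-4-yn-1-yl]-6-methoxy-1,2-dioxan-3-yl]acetic acid, via peroxy aldehyde 29 (not isolated)
Conditions: TEMPO (20 mol %), PhI(OAc)2 (2.5 equiv), MeCN/H2O, rt
Reagents that add atoms: water, O
Why: TEMPO/PhI(OAc)2 oxidation in aqueous acetonitrile takes the primary alcohol through the aldehyde hydrate to the carboxylic acid without base, so the β-peroxy aldehyde should not undergo β-elimination and the alkenes and alkyne are not attacked.

Compound list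
1 | propane-1,3-diol | OCCCO | starting material
2 | 3-[(4-methoxybenzyl)oxy]propan-1-ol | OCCCOCc1ccc(OC)cc1 | intermediate
3 | 3-[(4-methoxybenzyl)oxy]propanal | O=CCCOCc1ccc(OC)cc1 | intermediate
4 | vinylmagnesium bromide | C=C[Mg]Br | starting material
5 | racemic 5-[(4-methoxybenzyl)oxy]pent-1-en-3-ol | C=CC(O)CCOCc1ccc(OC)cc1 | intermediate
6 | (3S)-5-[(4-methoxybenzyl)oxy]pent-1-en-3-ol | C=C[C@@H](O)CCOCc1ccc(OC)cc1 | intermediate
7 | (3S)-5-[(4-methoxybenzyl)oxy]pent-1-en-3-yl methanesulfonate | C=C[C@@H](OS(C)(=O)=O)CCOCc1ccc(OC)cc1 | intermediate (not isolated)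
8 | (3R)-3-hydroperoxy-5-[(4-methoxybenzyl)oxy]pent-1-ene | C=C[C@H](OO)CCOCc1ccc(OC)cc1 | intermediate
9 | tetrahydrofuran | C1CCOC1 | starting material
10 | tert-butyl(4-iodobutoxy)diphenylsilane | CC(C)(C)[Si](OCCCCI)(c1ccccc1)c1ccccc1 | intermediate
11 | methoxyallene (1-methoxypropa-1,2-diene) | COC=C=C | starting material
12 | 1-lithio-1-methoxypropa-1,2-diene | [Li]C(OC)=C=C | intermediate (not isolated)
13 | tert-butyl[(5-methoxyhepta-5,6-dien-1-yl)oxy]diphenylsilane | C=C=C(OC)CCCCO[Si](c1ccccc1)(c1ccccc1)C(C)(C)C | intermediate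
14 | tert-butyl[(5,5-dimethoxyhept-6-en-1-yl)oxy]diphenylsilane | C=CC(OC)(OC)CCCCO[Si](c1ccccc1)(c1ccccc1)C(C)(C)C | intermediate
15 | (3R)-5-[(4-methoxybenzyl)oxy]pent-1-en-3-yl 7-[(tert-butyldiphenylsilyl)oxy]-3-methoxyhept-1-en-3-yl peroxide, both ketal epimers | C=C[C@@H](CCOCc1ccc(OC)cc1)OOC(OC)(C=C)CCCCO[Si](c1ccccc1)(c1ccccc1)C(C)(C)C | intermediate (key-step precursor)
16 | (3R)-6-{4-[(tert-butyldiphenylsilyl)oxy]butyl}-6-methoxy-3-{2-[(4-methoxybenzyl)oxy]ethyl}-3,6-dihydro-1,2-dioxine, both C6 epimers | COC1(CCCCO[Si](c2ccccc2)(c2ccccc2)C(C)(C)C)C=C[C@@H](CCOCc2ccc(OC)cc2)OO1 | intermediate (key-step product)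
17 | (3S)-6-{4-[(tert-butyldiphenylsilyl)oxy]butyl}-6-methoxy-3-{2-[(4-methoxybenzyl)oxy]ethyl}-1,2-dioxane, both C6 epimers | COC1(CCCCO[Si](c2ccccc2)(c2ccccc2)C(C)(C)C)CC[C@@H](CCOCc2ccc(OC)cc2)OO1 | intermediate
18 | (3S,6R)-6-{4-[(tert-butyldiphenylsilyl)oxy]butyl}-6-methoxy-3-{2-[(4-methoxybenzyl)oxy]ethyl}-1,2-dioxane | CC(C)(C)[Si](OCCCC[C@]1(OC)CC[C@@H](CCOCc2ccc(OC)cc2)OO1)(c1ccccc1)c1ccccc1 | intermediate
19 | (3S,6R)-6-(4-hydroxybutyl)-6-methoxy-3-{2-[(4-methoxybenzyl)oxy]ethyl}-1,2-dioxane | OCCCC[C@]1(OC)CC[C@@H](CCOCc2ccc(OC)cc2)OO1 | intermediate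
20 | (3S,6R)-6-methoxy-3-{2-[(4-methoxybenzyl)oxy]ethyl}-6-(4-oxobutyl)-1,2-dioxane | O=CCCC[C@]1(OC)CC[C@@H](CCOCc2ccc(OC)cc2)OO1 | intermediate
21 | (3S,6R)-6-methoxy-3-{2-[(4-methoxybenzyl)oxy]ethyl}-6-(pent-4-yn-1-yl)-1,2-dioxane | C#CCCC[C@]1(OC)CC[C@@H](CCOCc2ccc(OC)cc2)OO1 | intermediate
22 | dec-9-en-1-ol | C=CCCCCCCCCO | starting material
23 | dec-9-enal | C=CCCCCCCCC=O | intermediate
24 | undec-1-en-10-yne | C=CCCCCCCCC#C | intermediate
25 | chlorobis(cyclopentadienyl)[(1E)-undeca-1,10-dien-1-yl]zirconium | C=CCCCCCCC/C=C/[Zr](Cl)(C1C=CC=C1)C1C=CC=C1 | intermediate (not isolated)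
26 | (1E)-1-iodoundeca-1,10-diene | C=CCCCCCCC/C=C/I | intermediate
27 | (3S,6R)-6-[(6E)-hexadeca-6,15-dien-4-yn-1-yl]-6-methoxy-3-{2-[(4-methoxybenzyl)oxy]ethyl}-1,2-dioxane | C=CCCCCCCC/C=C/C#CCCC[C@]1(OC)CC[C@@H](CCOCc2ccc(OC)cc2)OO1 | intermediate
28 | 2-[(3S,6R)-6-[(6E)-hexadeca-6,15-dien-4-yn-1-yl]-6-methoxy-1,2-dioxan-3-yl]ethan-1-ol | C=CCCCCCCC/C=C/C#CCCC[C@]1(OC)CC[C@@H](CCO)OO1 | intermediate
29 | 2-[(3S,6R)-6-[(6E)-hexadeca-6,15-dien-4-yn-1-yl]-6-methoxy-1,2-dioxan-3-yl]acetaldehyde | C=CCCCCCCC/C=C/C#CCCC[C@]1(OC)CC[C@@H](CC=O)OO1 | intermediate (not isolated)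
30 | 2-[(3S,6R)-6-[(6E)-hexadeca-6,15-dien-4-yn-1-yl]-6-methoxy-1,2-dioxan-3-yl]acetic acid | C=CCCCCCCC/C=C/C#CCCC[C@]1(OC)CC[C@@H](CC(=O)O)OO1 | target

Total step count: 21. Longest linear sequence: 15 steps (steps 1–5, 9–15, 19–21).

Steps most likely to fail

1. Step 5. The secondary allylic mesylate may ionise or be attacked at the alkene terminus (SN2′), which would erode the configurational purity at C3, and the free hydroperoxide may be degraded by the base. Fallback: the hydroperoxide is resolved instead of being made by stereospecific inversion. The fallback sets out from racemic alcohol 5, which is mesylated and displaced as in step 5 without regard to stereochemistry, giving the racemic mesylate F1 and then the racemic hydroperoxide F2. F2 is added under PPTS catalysis to the 2-propenyl ether of (1R,2S)-2-phenylcyclohexanol, giving two diastereomeric perketals that contain no new stereocentre, the 3R perketal F3 and the 3S perketal F4, which are separated by chromatography. Hydrolysis of F3 (AcOH/THF/H2O) comes back to the route at hydroperoxide 8.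

2. Step 10. The ruthenium centre or its decomposition products may cleave or rearrange the O–O bond of substrate or product, or the hindered vinyl group on the ketal carbon may fail to engage so that the substrate oligomerises. Fallback: C4=C5 is made by cross-metathesis before any peroxide is present, and the ring is closed at O1–C6 instead. The fallback sets out from alcohol 6 and ketal 14, which are joined by cross-metathesis with the same catalyst to the E-configured hydroxy alkene ketal F5. Diimide from 2-nitrobenzenesulfonyl hydrazide and Et3N gives the saturated hydroxy ketal F6, and Ms2O/Et3N gives the mesylate F7. Displacement by hydroperoxide anion (urea·H2O2, CsOH·H2O, DMF), now at a saturated secondary carbon and with inversion, gives the hydroperoxy ketal F8. PPTS in CH2Cl2 closes the ring by intramolecular peroxyketal exchange and comes back to the route at compound 17.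

3. Step 9. The intermolecular exchange may stall at equilibrium, or the allyl-type oxocarbenium ion may be captured at its terminal carbon by hydroperoxide or methanol. Fallback: the O–O–C6 bond is put in first and the O–C3 bond is made by alkylation instead of acid exchange. The fallback sets out from ketal 14, which is exchanged with excess ethereal H2O2 (cat. PPTS) to the hydroperoxy ketal F9. F9 is alkylated with mesylate 7, generated from 6 as in step 5 (CsOH·H2O, DMF, 0 °C, SN2 with inversion), and comes back to the route at precursor 15.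

Further compounds
F1 | step 5 | racemic 5-[(4-methoxybenzyl)oxy]pent-1-en-3-yl methanesulfonate | C=CC(OS(C)(=O)=O)CCOCc1ccc(OC)cc1
F2 | step 5 | racemic 3-hydroperoxy-5-[(4-methoxybenzyl)oxy]pent-1-ene | C=CC(OO)CCOCc1ccc(OC)cc1
F3 | step 5 | (3R)-5-[(4-methoxybenzyl)oxy]pent-1-en-3-yl 2-{[(1R,2S)-2-phenylcyclohexyl]oxy}propan-2-yl peroxide | C=C[C@H](OOC(C)(C)O[C@@H]1CCCC[C@H]1c1ccccc1)CCOCc1ccc(OC)cc1
F4 | step 5 | (3S)-5-[(4-methoxybenzyl)oxy]pent-1-en-3-yl 2-{[(1R,2S)-2-phenylcyclohexyl]oxy}propan-2-yl peroxide | C=C[C@@H](OOC(C)(C)O[C@@H]1CCCC[C@H]1c1ccccc1)CCOCc1ccc(OC)cc1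
F5 | step 10 | (3S,4E)-10-[(tert-butyldiphenylsilyl)oxy]-6,6-dimethoxy-1-[(4-methoxybenzyl)oxy]dec-4-en-3-ol | O[C@@H](CCOCc1ccc(OC)cc1)/C=C/C(OC)(OC)CCCCO[Si](c1ccccc1)(c1ccccc1)C(C)(C)C
F6 | step 10 | (3R)-10-[(tert-butyldiphenylsilyl)oxy]-6,6-dimethoxy-1-[(4-methoxybenzyl)oxy]decan-3-ol | O[C@@H](CCOCc1ccc(OC)cc1)CCC(OC)(OC)CCCCO[Si](c1ccccc1)(c1ccccc1)C(C)(C)C
F7 | step 10 | (3R)-10-[(tert-butyldiphenylsilyl)oxy]-6,6-dimethoxy-1-[(4-methoxybenzyl)oxy]decan-3-yl methanesulfonate | CS(=O)(=O)O[C@@H](CCOCc1ccc(OC)cc1)CCC(OC)(OC)CCCCO[Si](c1ccccc1)(c1ccccc1)C(C)(C)C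
F8 | step 10 | (3S)-10-[(tert-butyldiphenylsilyl)oxy]-3-hydroperoxy-6,6-dimethoxy-1-[(4-methoxybenzyl)oxy]decane | OO[C@H](CCOCc1ccc(OC)cc1)CCC(OC)(OC)CCCCO[Si](c1ccccc1)(c1ccccc1)C(C)(C)C
F9 | step 9 | tert-butyl[(5-hydroperoxy-5-methoxyhept-6-en-1-yl)oxy]diphenylsilane | C=CC(OC)(OO)CCCCO[Si](c1ccccc1)(c1ccccc1)C(C)(C)C
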